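| flask | Q | Z | G | remark | time |
|---|---|---|---|---|---|
| zeta | 20 mM | 0.70 mM (held) | 0.90 mM | run made earlier |  |
| epsilon | 20 mM | 0.70 mM (held) | 1.4 mM | run made earlier |  |
| flask | 20 mM | 0.70 mM (held) | 0.64 mM |  | 80 min |

- zeta (time / min: D / %, E / %): 20.0: 9.0, 0; 40.0: 11.6, 6.2; 60.0: 15.6, 13.3; 80.0: 17.1, 19.8; 90.0: 17.6, 21.7
- epsilon (time / min: D / %, E / %): 20.0: 7.6, 4.5; 40.0: 11.7, 9.2; 60.0: 11.6, 18.4; 80.0: 11.7, 22.9; 90.0: 12.1, 29.5

(each reading ± 1 percentage point)

- percentages count the Q that a species holds: one J counts as two
- solid, in amounts per volume of the solution: Q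
- at the start none of L is dissolved
- the numbers in the tables scatter by 1 percentage point (one standard deviation)
- candidate steps: D + E -> J; Z <-> L; Q <-> D; D + L + G -> G + E
- at the start none of Q is in solution
- D means what is dissolved; the solid is not counted in it

- concentration of D at 80 min, in mM
- concentration of E at 80 min, in mM
- concentration of Q at 80 min, in mM

Set the flask beside the zeta run: the same Q and Z, but G falls from 0.90 mM to 0.64 mM. At 80.0 min, D + E read 36.9% of the charge in zeta and 34.6% in epsilon, although epsilon held more G. So I took 35.8% as D + E in the flask too, and let G divide it between them.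

I carried one quantity, the E clock: the half-life of D against conversion to E, a pseudo-first-order half-life, taken as proportional to 1/G. The area under zeta's D fractions up to 80.0 min was 8.95 min. Set against zeta's E, that gave a clock of 31.3 min. The flask's clock was therefore slower, 44.1 min, so I expected more D and less E there than in zeta.

With zeta's area, the flask gave E 14.1% and D 21.7%. That D exceeded zeta's, so I scaled the area by it and went round again: E 17.8%. I took the mean of the two rounds as my estimate: E 16.0%, D 19.8%, and Q 64.2% with J uncounted.

The forecast said D 3.9 mM, E 3.1 mM and Q 12.4 mM, on the ground that “E forms at a rate proportional to G·D”.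

The flask gave D 4.06 mM, E 3.07 mM and Q 12.3 mM, or 20.3%, 15.4% and 61.5% of the charge.

    D + E → J (k = 0.842 M⁻¹ min⁻¹)
    Z ⇌ L, rate k2*(csat - [L]) (kL = 13.2 min⁻¹)
    Q ⇌ D, rate k3*(cs3 - [D]) while solid is left; crystals form when [D] > cs3 (solubility = 17.0 mM, k = 0.00672 min⁻¹)
    D + L + G → G + E (k = 35200 M⁻² min⁻¹)

At 37.3 min the flask made D 2.01 times as fast as it used it, net. My E clock of 44.1 min was shorter than the flask's half-life of D by the J step, 4.5 h at 80.0 min, and J stood at 2.85% then. The neighbouring flask, charged with 8.0 mM of Q at the same G, had the same clock, and its E over D was 0.758 against 0.756 in the flask, with its Q down to 3.81% of its charge.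

The data come from a simulation from invented constants.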